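We have 3 questions on one flask, in which solid substrate feeds a solution where the reagent also destroys itself.

    solid substrate ⇌ dissolved substrate, rate k1*(cs1 - [dissolved substrate]) while solid is left; crystals form when [dissolved substrate] > cs1 (cs1 = 0.53 mM, k1 = 0.133 s⁻¹)
    dissolved substrate + reagent → target (k2 = 186 M⁻¹ s⁻¹)
    2 reagent → self-condensation product (k3 = 140 M⁻¹ s⁻¹)
    reagent + target ⇌ idle adduct, settled at all times (K4 = 360 M⁻¹)

solid substrate 0.0010 M; reagent 2.00 mM; time 1.0 min

- the target and idle adduct together standing at 1.0 min, as a percentage of the solid substrate charged
- the change that raises the amount of target and idle adduct together at 1.0 min, in percent of the solid substrate charged most ("none" if none brings more than 2 percentage points) (autumn / dusk / dawn / none)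
- amount of target and idle adduct together at 1.0 min, in percent of the solid substrate charged, after dawn

- autumn: doubling the amount of reagent, all else as stated
- dusk: doubling the solubility in step 1, all else as stated
- dawn: doubling the dissolution coefficient of step 1, all else as stated

- amounts and yields of target count idle adduct too
- a doubled species enters its step squared and goes two at a time
- given per volume of solution although it is solid: solid substrate
- at the start none of the solid substrate is in solution
- run time (flask): 1.0 min

By our own reckoning, the reagent's first half-life by self-condensation is 1.79 s, shorter than the dissolution time of 7.52 s, so the reagent meets a thin solution. We take the level delivered in that half-life as c(dissolved substrate), and the selectivity factor from the two rate constants: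

a = k1 · t½ · cs1 = 0.126 mM

σ = k2 / (2 k3) = 0.664

n = σ a / c(reagent) = 0.0418

This n, the share number, is the reagent taken by step 2 per reagent taken by step 3 at the charged reagent and level a. Holding a fixed, the reagent's rate law integrates in closed form to its end:

target per charged reagent = n ln(1 + 1/n)

That gives 26.9% of the solid substrate charged. Doubling a gives 42.8%, while autumn gives 19.1%. One number is not enough for the ranking, since n holds k1 and cs1 as a product and so puts dawn and dusk level. But cs1 also moves the saturation ceiling, so we choose dusk.

The forecast gives 33%, dusk and 41%, its first yield above ours, on the ground that the yield follows “how much substrate is in solution during those seconds”.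

The simulation gives 33.0%, dusk and 41.0%, with gains of 13 percentage points for dusk, 8 points for dawn and 3.6 points for autumn. The neighbouring flask charges 6.0 × 10⁻⁴ M of solid substrate. Since n contains no solid charge, it stays 0.0418, and the reckoning there gives 44.8%. Reckoned over simulated, the ratio is 0.815 for the flask and 0.841 for the neighbouring flask. The simulation of that neighbouring flask gives 53.3%, or 0.320 mM of target and idle adduct together, against 0.330 mM in the flask.

(The rate constants were set for the occasion; the run is a simulation.)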